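0.0468 /min: that is how fast the green run at 20 °C makes target, in fractions of the solid substrate charged per minute, against 0.0153 /min in violet at 0 °C. I call this the charge rate, an initial rate normalised to the charge.

| setting | violet | green | alder | ash |
|---|---|---|---|---|
| solid substrate | 0.070 M | 0.11 M | 0.050 M | 0.050 M |
| partner | 0.70 equiv | 0.70 equiv | 0.700 equiv | 0.700 equiv |
| temperature | 0 °C | 20 °C | 35 °C | 5 °C |
| remark | run made earlier | run made earlier |  |  |
| time |  |  | 2.0 min | 2.0 min |

| run | time / min | target / % | solid substrate / % |
|---|---|---|---|
| violet | 2.50 | 3.7 | 93.2 |
| violet | 5.00 | 7.4 | 88.3 |
| violet | 8.00 | 14.0 | 83.7 |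
| violet | 12.0 | 18.5 | 80.1 |
| violet | 15.0 | 23.0 | 73.1 |
| green | 0.417 | 0.8 | 98.0 |
| green | 0.667 | 1.7 | 95.3 |
| green | 1.00 | 4.6 | 95.7 |
| green | 2.00 | 9.0 | 89.9 |
| green | 3.00 | 14.3 | 84.5 |
| green | 5.00 | 23.4 | 74.3 |

(scatter of a reading: 1 percentage point)

* the flask that comes out highest in amount of target, in percent of the solid substrate charged, or "all alike" when all lie within 1.5 percentage points (alder / ash / all alike)
* target at the end, in percent of the solid substrate charged, alder
* target at the end, in percent of the solid substrate charged, ash

- solid substrate is a solid; its amount is given per volume of the solution
- the analysis behind the earlier runs scatters by 1 percentage point, standard deviation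
- at the start none of the solid substrate is in solution
- what has only dissolved of solid substrate counts as not reacted

Between those two temperatures the charge rate grows by the temperature factor, the green charge rate over the violet one, 3.05. I spread this factor evenly on a logarithmic scale of temperature, starting from violet, and I get 21.6% of the charge as target for alder and 4.05% for ash.

My first doubt is a lag. The green line through the origin asks 1.95% at 0.417 min and the reading is 0.8%. The next reading also lies low, 1.7% at 0.667 min against 3.12% on the line, so I can't exclude a short lag. I leave it out of my reckoning as an open risk.

My second doubt is the partner. Alder's 21.6% stands below the 0.700 equiv of partner charged, so the straight line can last to 2.0 min.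

The third doubt I can't compute away: green also holds 1.57 times violet's charge, so the factor may mix charge with temperature. If the molar rate ignored the charge, alder would reach 66.7%. But violet, green, alder and ash carry partner at the same equivalents, so partner moves with the charge, and I bet on 21.6%.

The forecast takes the opposite side: its rate “should not depend on the charge”. It names alder as highest, with 50% for alder and 6% for ash, so on alder it differs from my reckoning.

The flasks give 24.0% for alder and 5.64% for ash, and alder is highest.

    open intermediate + second intermediate → target (k = 13.5 /M/s, Ea = 37.0 kJ/mol)
    partner → second intermediate (k = 0.00701 /s, Ea = 75.0 kJ/mol)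
    solid substrate ⇌ starting material, rate k3*(cs3 - [starting material]) while solid is left; crystals form when [starting material] > cs3 (solubility = 2.50 mM, k = 0.0943 /s)
    starting material ⇌ open intermediate (K = 0.383, k = 0.0154 /s, Ea = 74.0 kJ/mol, ΔH = −46.0 kJ/mol)
    (constants at 5 °C)

Alder stands at 11.8% after 1.00 min and 24.0% after 2.00 min, a charge rate of 0.120 /min against my 0.108 /min. The same reckoning on the neighbour, ash repeated at −10 °C, carries the factor 3.05 down from violet and gives 1.76% of the charge as target in 2.0 min. That neighbour gives 0.672%, with 88% of its partner still unbound and 4.88% of the charge standing as starting material.

Readings and results stem from a simulated flask for an exercise; the scatter is artificial.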